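The cyclohexane ring carries C7 (on C1), the C6 oxygen and the C5 oxygen on three adjacent carbons, all cis. Next to them sit C3 and C4, whose trans Cl/OH pair is a masked alkene. This is the pattern of an endo adduct of a (1E)-1-oxy-2-methylbutadiene with a cis dienophile.
Late disconnections: both angelates (mixed-anhydride esterification), the C10 carbinol (CBS reduction) and C8–C9 (boron aldol of the C7(=CH2)–C8HO enal with a 3-methyl-3-silyloxybutan-2-one enolate).
Before that: the enal comes from the butenolide carbinol C7 and its CH2O arm C8, Cl/OH from the β-epoxide, and the C6 acetate from a C6 methyl ketone by Baeyer–Villiger oxidation. The acetate carbonyl carbon is the old lactone carbonyl carbon.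
Ring order: the lactone ring comes in with the (S)-butenolide, the only carbocycle closes onto it, cis-fused, in the Diels–Alder reaction, and the lactone is then opened for good.
Key step: step 3

Convention: ring C1 bears the side chain, C2 is CH2, C3 bears Cl, C4 bears Me and OH, C5 the angelate, C6 the acetate. In the chain, C7 is the methylene-bearing carbon, C8 the carbinol, C9 CH2, C10 the angelate carbon and C11 is CMe2OH. β is the ring face that carries C7 and α the opposite face. In this numbering the target is 1R,3S,4S,5S,6S,8R,10R. Ang = (Z)-2-methylbut-2-enoyl, Ipc = isopinocampheyl.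
Assumption: (−)-Ipc2BCl is taken to send a methyl ketone enolate to the Re face of an aldehyde, the reverse of its sense with ethyl ketones. If the sense proves opposite, (+)-Ipc2BCl is used in the same step.

Step 1
Reactants: 1 tiglic aldehyde [(E)-2-methylbut-2-enal]
Product: 2 triethyl{[(1E)-2-methylbuta-1,3-dien-1-yl]oxy}silane
Conditions: TESOTf, Et3N, Et2O, 0 °C to rt
Reagents that add atoms: triethylsilyl trifluoromethanesulfonate, CC[Si](CC)(CC)OS(=O)(=O)C(F)(F)F
Why: Silyl dienol ether formation by soft enolisation, in which O-silylation of the s-trans enal and γ-deprotonation by Et3N should give mainly the 1E isomer (any 1Z isomer cannot reach a reactive s-cis geometry and is a spectator in step 3); TES is chosen so that C5–O can later be freed before the other silyl ethers.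

Step 2
Reactants: 3 (S)-5-(hydroxymethyl)furan-2(5H)-one
Product: 4 (S)-5-{[tert-butyl(diphenyl)silyl]oxymethyl}furan-2(5H)-one
Conditions: TBDPSCl, imidazole, CH2Cl2, 0 °C to rt
Reagents that add atoms: tert-butyl(chloro)diphenylsilane, CC(C)(C)[Si](Cl)(c1ccccc1)c1ccccc1
Why: Imidazole-promoted silylation of a primary alcohol is too weakly basic to deprotonate the γ-position, so the (S) centre (future C7) should stay intact, and the bulky TBDPS arm is what shields one face in step 3.

Step 3
Reactants: 2 triethylsilyl dienol ether; 4 TBDPS butenolide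
Product: 5 cis-fused cyclohexene lactone adduct (lactone carbonyl on C6, carbinol carbon C7 on C1, OTES on C5, all β)
Conditions: 2 (excess), BHT (cat.), toluene (concentrated), sealed tube, 150 °C
Reagents that add atoms: none
Why: A concerted, asynchronous, normal-electron-demand [4+2] cycloaddition forms C1–C2 and C5–C6; the thermal Diels–Alder reaction of 5-substituted furan-2(5H)-ones with 1-oxygenated dienes is a known reaction type. The six-membered carbocycle closes by the cycloaddition itself and is cis-fused to the lactone because the cis geometry of the dienophile is carried over suprafacially. The 1-silyloxy group places the largest HOMO coefficient on the unsubstituted diene terminus, which bonds to the β-carbon of the butenolide, so the oxygenated terminus (C5) joins the α-carbon (C6); this ortho preference must outweigh the weaker, opposing para preference of the 2-methyl group. C1 and C6 are set by the butenolide stereocentre C7, whose silyloxymethyl arm blocks one face so that the diene adds anti to it. C5 is set by the 1E geometry of the dienol ether together with endo approach (lactone carbonyl under the diene), which puts the C5 silyloxy group cis to the C6 carbonyl carbon and to C7. The step therefore needs regio-, endo- and facial selectivity, and excess diene, high concentration and a radical inhibitor offset the low reactivity of the butenolide.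

Step 4
Reactants: 5 lactone adduct
Product: 6 C7-hydroxy Weinreb amide
Conditions: MeNH(OMe)·HCl, AlMe3, CH2Cl2, 0 °C to rt; aqueous work-up, used crude
Reagents that add atoms: N,O-dimethylhydroxylamine hydrochloride, CNOC.Cl
Why: Aluminium-amide aminolysis of a γ-lactone (Weinreb amide formation) cleaves only the acyl–oxygen bond, so C6 and C7 keep their configuration; the hydroxy amide is carried on at once because it can relactonise.

Step 5
Reactants: 6 hydroxy Weinreb amide
Product: 7 C7-OTBS Weinreb amide
Conditions: TBSOTf, 2,6-lutidine, CH2Cl2, −78 to 0 °C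
Reagents that add atoms: tert-butyldimethylsilyl trifluoromethanesulfonate, CC(C)(C)[Si](C)(C)OS(=O)(=O)C(F)(F)F
Why: Silyl triflate silylation of the hindered secondary C7 alcohol blocks relactonisation, and TBS lies between TES (C5) and TBDPS (C8) in acid lability, so the three oxygens can be freed one after another.

Step 6
Reactants: 7 Weinreb amide
Product: 8 C6 methyl ketone
Conditions: MeMgBr, THF, −20 to 0 °C; pH 7 buffer
Reagents that add atoms: methylmagnesium bromide, C[Mg]Br
Why: Weinreb ketone synthesis, in which the magnesium-chelated tetrahedral adduct survives until the quench, so one methyl group is added and the lactone carbonyl carbon becomes the acetyl carbonyl; low temperature and a neutral quench should spare the epimerisable C6 centre and the β-silyloxy group.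

Step 7
Reactants: 8 methyl ketone
Product: 9 C5 allylic alcohol
Conditions: HF·pyridine, pyridine, THF, 0 °C
Reagents that add atoms: none
Why: Selective desilylation, since pyridine-buffered HF cleaves a TES ether far faster than TBS or TBDPS ethers, and the near-neutral medium should avoid dehydration or C6 epimerisation of the β-hydroxy ketone.

Step 8
Reactants: 9 allylic alcohol
Product: 10 3β,4β-epoxy alcohol
Conditions: VO(acac)2 (cat.), t-BuOOH (decane), CH2Cl2, 0 °C to rt
Reagents that add atoms: tert-butyl hydroperoxide, CC(C)(C)OO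
Why: Hydroxyl-directed vanadium-catalysed epoxidation of an allylic alcohol, in which the C5 alkoxide binds vanadium and the bound peroxide delivers oxygen to the β face; this sets C3 and C4 cis to C5–OH although that face is the more crowded one.

Step 9
Reactants: 10 epoxy alcohol methyl ketone
Product: 11 C6 acetate with C5–OH free
Conditions: mCPBA, NaHCO3, CH2Cl2, rt
Reagents that add atoms: 3-chloroperoxybenzoic acid, O=C(OO)c1cccc(Cl)c1
Why: Baeyer–Villiger oxidation, in which the secondary carbon C6 migrates in the Criegee adduct in preference to methyl and with retention, so the C6–O bond forms on the β face and the former lactone carbonyl becomes the acetate carbonyl; no alkene is left to compete and the buffer protects the epoxide.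

Step 10
Reactants: 11 epoxy alcohol acetate
Product: 12 C5 angelate epoxide
Conditions: angelic acid, 2,4,6-trichlorobenzoyl chloride, Et3N, toluene, rt; then 11, 80 °C
Reagents that add atoms: angelic acid, C/C=C(/C)C(=O)O
Why: Yamaguchi-type mixed-anhydride esterification without DMAP is the known way to make angelates without Z to E isomerisation; C5–OH is the only free hydroxyl, and the aprotic, weakly basic medium should keep acetyl migration from C6 slower than acylation.

Step 11
Reactants: 12 angelate epoxide
Product: 13 3α-chloro-4β-hydroxy compound (chlorohydrin)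
Conditions: Li2CuCl4, THF, 0 °C to rt; H2O
Reagents that add atoms: dilithium tetrachlorocuprate Li2CuCl4, [Li+].[Li+].[Cu+2].[Cl-].[Cl-].[Cl-].[Cl-]
Why: Lewis-acid-assisted SN2 opening of the epoxide by chloride (Fürst–Plattner trans-diaxial opening), in which chloride attacks secondary C3 from the α face with inversion in the half-chair that keeps the C1 branch equatorial; C4 is tertiary and deactivated by the C5 acyloxy group and the β esters cannot reach the rear side, so Cl becomes 3α and C4–OH stays β.

Step 12
Reactants: 13 chlorohydrin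
Product: 14 C7 alcohol
Conditions: aq. HF, MeCN, 0 °C
Reagents that add atoms: none
Why: Acid-type desilylation, since aqueous HF removes the secondary TBS ether while the far more robust primary TBDPS ether, the esters and the chlorohydrin should survive.

Step 13
Reactants: 14 C7 alcohol
Product: 15 C7 ketone
Conditions: Dess–Martin periodinane, NaHCO3, CH2Cl2, 0 °C to rt
Reagents that add atoms: none
Why: Dess–Martin oxidation runs under neutral buffered conditions, touches only the secondary C7 alcohol (C4–OH is tertiary) and should trigger neither β-elimination of the C6 acetate nor epimerisation at C1.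

Step 14
Reactants: 15 C7 ketone
Product: 16 C7 methylene compound
Conditions: Zn, CH2Br2, TiCl4 (reagent pre-formed in THF, −40 to 5 °C), CH2Cl2, 0 °C to rt
Reagents that add atoms: dibromomethane, BrCBr
Why: Takai–Lombardo methylenation uses a non-basic gem-dimetallic reagent that converts ketones but not esters into methylene groups and suits enolisable ketones, so the C1 centre and the β-acetoxy group should be kept.

Step 15
Reactants: 16 allylic TBDPS ether
Product: 17 primary allylic alcohol
Conditions: HF·pyridine, THF, 0 °C to rt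
Reagents that add atoms: none
Why: Fluoride cleavage of the last silyl ether with acidic HF·pyridine rather than a basic fluoride source avoids closure of the chlorohydrin to the epoxide and acyl migration.

Step 16
Reactants: 17 allylic alcohol
Product: 18 C8 enal (2-substituted acrolein)
Conditions: MnO2, CH2Cl2, rt
Reagents that add atoms: none
Why: MnO2 oxidation is neutral and selective for the allylic primary alcohol and should stop at the aldehyde.

Step 17
Reactants: 19 3-hydroxy-3-methylbutan-2-one
Product: 20 3-methyl-3-(triethylsilyloxy)butan-2-one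
Conditions: TESOTf, 2,6-lutidine, CH2Cl2, 0 °C
Reagents that add atoms: triethylsilyl trifluoromethanesulfonate, CC[Si](CC)(CC)OS(=O)(=O)C(F)(F)F
Why: Silyl triflate silylation is the standard protection of a tertiary alcohol; it removes the acidic proton and leaves the methyl group as the only enolisable site.

Step 18
Reactants: 18 enal; 20 TES-protected ketone
Product: 23 (8R)-aldol adduct, via diisopinocampheylboron enolate 21 (not isolated), via boron aldolate 22 (not isolated)
Conditions: 20 (excess), (−)-Ipc2BCl, Et3N, Et2O, 0 °C; then 18, −78 to −20 °C; H2O2, pH 7 buffer, MeOH, 0 °C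
Reagents that add atoms: none
Why: Boron-mediated aldol reaction of a methyl ketone under reagent control, in which Ipc2BCl/Et3N enolises the only available methyl group and the chiral ligands should steer the enolate to the Re face of the C8 aldehyde, forming C8–C9 and the 8R carbinol; this type of control is moderate, but the C8 epimers are separable diastereomers, and excess enolate allows for the free C4–OH.

Step 19
Reactants: 23 aldol adduct
Product: 24 C8-OTES ketone
Conditions: TESCl, imidazole, CH2Cl2, 0 °C
Reagents that add atoms: chlorotriethylsilane, CC[Si](Cl)(CC)CC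
Why: Chlorosilane/imidazole silylation distinguishes the secondary allylic C8–OH from the hindered tertiary C4–OH and fixes the difference between C8–O and C10–O that the target demands.

Step 20
Reactants: 24 C10 ketone
Product: 25 (10R)-alcohol
Conditions: (S)-Me-CBS [(S)-1-methyl-3,3-diphenyltetrahydro-1H,3H-pyrrolo[1,2-c][1,3,2]oxazaborole], BH3·SMe2, THF, −30 °C; MeOH
Reagents that add atoms: none
Why: Corey–Bakshi–Shibata reduction, in which the large size difference between the quaternary C11 arm and the C9 methylene arm (a pinacolone-like ketone) should let the (S)-catalyst deliver hydride to give the 10R alcohol, 1,3-anti to C8; the esters are inert and the hindered 1,1-disubstituted alkene should react more slowly than the catalysed ketone reduction.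

Step 21
Reactants: 25 C10 alcohol
Product: 26 bis-angelate bis-TES ether
Conditions: angelic acid, 2,4,6-trichlorobenzoyl chloride, Et3N, toluene, rt; then 25, 80 °C
Reagents that add atoms: angelic acid, C/C=C(/C)C(=O)O
Why: The same DMAP-free Yamaguchi-type angeloylation applies because C10–OH is the only free secondary alcohol, the tertiary C4–OH does not acylate, and triethylamine is too weak a base to close the chlorohydrin.

Step 22
Reactants: 26 bis-TES ether
Product: 27 CNP0124048.1 (target)
Conditions: HF·pyridine, pyridine, THF, 0 °C to rt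
Reagents that add atoms: none
Why: Fluoride-induced cleavage of both TES ethers under weakly acidic conditions frees C8–OH and C11–OH without ester migration, angelate isomerisation or epoxide formation.

Compound list
1 | tiglic aldehyde, (E)-2-methylbut-2-enal | C/C=C(\C)C=O | starting material
2 | triethyl{[(1E)-2-methylbuta-1,3-dien-1-yl]oxy}silane | C=C/C(C)=C/O[Si](CC)(CC)CC | intermediate
3 | (S)-5-(hydroxymethyl)furan-2(5H)-one | O=C1O[C@H](CO)C=C1 | starting material
4 | (S)-5-{[tert-butyl(diphenyl)silyl]oxymethyl}furan-2(5H)-one | O=C1O[C@H](CO[Si](c2ccccc2)(c2ccccc2)C(C)(C)C)C=C1 | intermediate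
5 | (3S,3aS,7S,7aS)-3-{[tert-butyl(diphenyl)silyl]oxymethyl}-6-methyl-7-(triethylsilyloxy)-3a,4,7,7a-tetrahydro-2-benzofuran-1(3H)-one (cis-fused adduct) | O=C1O[C@H](CO[Si](c3ccccc3)(c3ccccc3)C(C)(C)C)[C@H]2CC=C(C)[C@@H](O[Si](CC)(CC)CC)[C@@H]12 | intermediate
6 | cyclohex-3-ene with 1β-[(1S)-2-(TBDPSO)-1-hydroxyethyl], 4-methyl, 5β-OTES, 6β-C(=O)N(OMe)Me | CC(C)(C)[Si](c1ccccc1)(c1ccccc1)OC[C@@H](O)[C@H]1CC=C(C)[C@@H](O[Si](CC)(CC)CC)[C@H]1C(=O)N(C)OC | intermediate
7 | as 6, with (7S)-OTBS | CC(C)(C)[Si](c1ccccc1)(c1ccccc1)OC[C@@H](O[Si](C)(C)C(C)(C)C)[C@H]1CC=C(C)[C@@H](O[Si](CC)(CC)CC)[C@H]1C(=O)N(C)OC | intermediate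
8 | as 7, with 6β-acetyl in place of the amide | CC(C)(C)[Si](c1ccccc1)(c1ccccc1)OC[C@@H](O[Si](C)(C)C(C)(C)C)[C@H]1CC=C(C)[C@@H](O[Si](CC)(CC)CC)[C@H]1C(C)=O | intermediate
9 | as 8, with 5β-OH free | CC(C)(C)[Si](c1ccccc1)(c1ccccc1)OC[C@@H](O[Si](C)(C)C(C)(C)C)[C@H]1CC=C(C)[C@@H](O)[C@H]1C(C)=O | intermediate
10 | 3β,4β-epoxide of 9 (epoxide cis to 5β-OH) | CC(C)(C)[Si](c1ccccc1)(c1ccccc1)OC[C@@H](O[Si](C)(C)C(C)(C)C)[C@H]1C[C@H]2O[C@@]2(C)[C@@H](O)[C@H]1C(C)=O | intermediate
11 | as 10, with 6β-OAc in place of acetyl | CC(C)(C)[Si](c1ccccc1)(c1ccccc1)OC[C@@H](O[Si](C)(C)C(C)(C)C)[C@H]1C[C@H]2O[C@@]2(C)[C@@H](O)[C@H]1OC(C)=O | intermediate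
12 | as 11, with 5β-OAng | CC(C)(C)[Si](c1ccccc1)(c1ccccc1)OC[C@@H](O[Si](C)(C)C(C)(C)C)[C@H]1C[C@H]2O[C@@]2(C)[C@@H](OC(=O)/C(C)=C\C)[C@H]1OC(C)=O | intermediate
13 | cyclohexane with 3α-Cl, 4β-OH/4α-Me, 5β-OAng, 6β-OAc, 1β-[(1S)-1-(TBSO)-2-(TBDPSO)ethyl] | CC(C)(C)[Si](c1ccccc1)(c1ccccc1)OC[C@@H](O[Si](C)(C)C(C)(C)C)[C@H]1C[C@H](Cl)[C@@](C)(O)[C@@H](OC(=O)/C(C)=C\C)[C@H]1OC(C)=O | intermediate
14 | as 13, with (7S)-OH free | CC(C)(C)[Si](c1ccccc1)(c1ccccc1)OC[C@@H](O)[C@H]1C[C@H](Cl)[C@@](C)(O)[C@@H](OC(=O)/C(C)=C\C)[C@H]1OC(C)=O | intermediate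
15 | C7 ketone, 1β-[2-(TBDPSO)acetyl] | CC(C)(C)[Si](c1ccccc1)(c1ccccc1)OCC(=O)[C@H]1C[C@H](Cl)[C@@](C)(O)[C@@H](OC(=O)/C(C)=C\C)[C@H]1OC(C)=O | intermediate
16 | C7 methylene compound, 1β-[3-(TBDPSO)prop-1-en-2-yl] | CC(C)(C)[Si](c1ccccc1)(c1ccccc1)OCC(=C)[C@H]1C[C@H](Cl)[C@@](C)(O)[C@@H](OC(=O)/C(C)=C\C)[C@H]1OC(C)=O | intermediate
17 | allylic alcohol, 1β-(3-hydroxyprop-1-en-2-yl) | OCC(=C)[C@H]1C[C@H](Cl)[C@@](C)(O)[C@@H](OC(=O)/C(C)=C\C)[C@H]1OC(C)=O | intermediate
18 | enal, 1β-(3-oxoprop-1-en-2-yl) | O=CC(=C)[C@H]1C[C@H](Cl)[C@@](C)(O)[C@@H](OC(=O)/C(C)=C\C)[C@H]1OC(C)=O | intermediate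
19 | 3-hydroxy-3-methylbutan-2-one | CC(=O)C(C)(C)O | starting material
20 | 3-methyl-3-(triethylsilyloxy)butan-2-one | CC(=O)C(C)(C)O[Si](CC)(CC)CC | intermediate
21 | diisopinocampheylboron enolate of 20 | C=C(OB([C@@H]1C[C@@H]2C[C@H]([C@H]1C)C2(C)C)[C@@H]1C[C@@H]2C[C@H]([C@H]1C)C2(C)C)C(C)(C)O[Si](CC)(CC)CC | intermediate
22 | (8R)-O-diisopinocampheylboryl aldolate | C=C([C@H](OB([C@@H]2C[C@@H]3C[C@H]([C@H]2C)C3(C)C)[C@@H]2C[C@@H]3C[C@H]([C@H]2C)C3(C)C)CC(=O)C(C)(C)O[Si](CC)(CC)CC)[C@H]1C[C@H](Cl)[C@@](C)(O)[C@@H](OC(=O)/C(C)=C\C)[C@H]1OC(C)=O | intermediate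
23 | (8R)-aldol: C8–OH, C10 ketone, C11–OTES | C=C([C@H](O)CC(=O)C(C)(C)O[Si](CC)(CC)CC)[C@H]1C[C@H](Cl)[C@@](C)(O)[C@@H](OC(=O)/C(C)=C\C)[C@H]1OC(C)=O | intermediate
24 | as 23, with (8R)-OTES | C=C([C@H](O[Si](CC)(CC)CC)CC(=O)C(C)(C)O[Si](CC)(CC)CC)[C@H]1C[C@H](Cl)[C@@](C)(O)[C@@H](OC(=O)/C(C)=C\C)[C@H]1OC(C)=O | intermediate
25 | as 24, with (10R)-OH (8,10-anti) | C=C([C@H](O[Si](CC)(CC)CC)C[C@@H](O)C(C)(C)O[Si](CC)(CC)CC)[C@H]1C[C@H](Cl)[C@@](C)(O)[C@@H](OC(=O)/C(C)=C\C)[C@H]1OC(C)=O | intermediate
26 | as 25, with (10R)-OAng | C=C([C@H](O[Si](CC)(CC)CC)C[C@@H](OC(=O)/C(C)=C\C)C(C)(C)O[Si](CC)(CC)CC)[C@H]1C[C@H](Cl)[C@@](C)(O)[C@@H](OC(=O)/C(C)=C\C)[C@H]1OC(C)=O | intermediate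
27 | CNP0124048.1, (1R,3S,4S,5S,6S,8R,10R) in the numbering above | C=C([C@H](O)C[C@@H](OC(=O)/C(C)=C\C)C(C)(C)O)[C@H]1C[C@H](Cl)[C@@](C)(O)[C@@H](OC(=O)/C(C)=C\C)[C@H]1OC(C)=O | target

Total step count: 22. Longest linear sequence: 20 (step 1 or 2, steps 3–16, steps 18–22).

Steps most likely to fail

1. Step 3. The butenolide is a sluggish dienophile. Thermal decay of the dienol ether, loss of endo selectivity, or leakage towards the regiochemistry favoured by the 2-methyl group may therefore outrun the wanted cycloaddition.
Fallback (activated dienophile), setting out from 4: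
- Addition of Br2 in CH2Cl2 should give the trans-dibromolactone F1.
- Et3N should then remove HBr to give the 3-bromobutenolide F2.
- The lowered LUMO of F2 should allow cycloaddition with 2 at a clearly lower temperature, with the same anti-facial control, to give the 7a-bromo adduct F3.
- Radical debromination with Bu3SnH/AIBN in toluene at 80 °C should deliver hydrogen to the convex face of the C6 radical. A radical does not expel the neighbouring silyloxy group. The cis ring fusion is restored and the route is rejoined at 5.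

2. Step 9. Three things may go wrong:
- Formation of the Criegee adduct at the ketone, which is flanked by two cis neighbours, may be too slow.
- Prolonged contact with the carboxylic acid may open the epoxide.
- The new acetate may migrate to the free C5–OH.
Fallback (change of substrate so that a forcing peracid can be used), setting out from 10:
- The epoxide is opened first, directed by the free C5–OH, with Et2NH·HCl and Ti(OiPr)4 in CH2Cl2 to give the chlorodiol ketone F4.
- The cis C4/C5 diol is tied up with 2,2-dimethoxypropane and PPTS as the acetonide ketone F5.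
- F5 has no epoxide, alkene or free hydroxyl left. It should tolerate CF3CO3H (from urea·H2O2 and (CF3CO)2O, with Na2HPO4, in CH2Cl2 at 0 °C) and give the acetonide acetate F6.
- Aqueous acetic acid should free the chlorodiol acetate F7.
- The mixed-anhydride angeloylation of step 10 acylates the secondary C5–OH of F7 only, and the route is rejoined at 13.

3. Step 14. Enolisation of the β-acetoxy ketone may lead to loss of the C6 acetate or epimerisation at C1. The hindered carbonyl may resist the reagent, or low-valent metal species may attack the chlorohydrin.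
Fallback (stepwise Peterson olefination), setting out from 15:
- The weakly basic reagent made from Me3SiCH2MgCl and CeCl3 in THF at −78 °C should add to the ketone much faster than to the esters. It gives the β-hydroxysilane F8; both C7 epimers serve.
- HF·pyridine in THF should then bring about the acid-type Peterson elimination and the cleavage of the TBDPS ether in one operation. Step 15 is skipped and the route is rejoined at 17.

Further compounds
F1 | step 3 | (5R)-3,4-trans-dibromo-5-{[tert-butyl(diphenyl)silyl]oxymethyl}dihydrofuran-2(3H)-one (4-Br trans to the C5 arm) | O=C1O[C@H](CO[Si](c2ccccc2)(c2ccccc2)C(C)(C)C)[C@@H](Br)[C@@H]1Br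
F2 | step 3 | (S)-3-bromo-5-{[tert-butyl(diphenyl)silyl]oxymethyl}furan-2(5H)-one | O=C1O[C@H](CO[Si](c2ccccc2)(c2ccccc2)C(C)(C)C)C=C1Br
F3 | step 3 | 7a-bromo analogue of adduct 5 (Br on C6, α) | O=C1O[C@H](CO[Si](c3ccccc3)(c3ccccc3)C(C)(C)C)[C@H]2CC=C(C)[C@@H](O[Si](CC)(CC)CC)[C@@]12Br
F4 | step 9 | chlorodiol ketone: 3α-Cl, 4β-OH, 5β-OH, 6β-acetyl, (7S)-OTBS, C8–OTBDPS | CC(C)(C)[Si](c1ccccc1)(c1ccccc1)OC[C@@H](O[Si](C)(C)C(C)(C)C)[C@H]1C[C@H](Cl)[C@@](C)(O)[C@@H](O)[C@H]1C(C)=O
F5 | step 9 | C4,C5-acetonide of F4 | CC(C)(C)[Si](c1ccccc1)(c1ccccc1)OC[C@@H](O[Si](C)(C)C(C)(C)C)[C@H]1C[C@H](Cl)[C@@]2(C)OC(C)(C)O[C@H]2[C@H]1C(C)=O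
F6 | step 9 | acetonide with 6β-OAc | CC(C)(C)[Si](c1ccccc1)(c1ccccc1)OC[C@@H](O[Si](C)(C)C(C)(C)C)[C@H]1C[C@H](Cl)[C@@]2(C)OC(C)(C)O[C@H]2[C@H]1OC(C)=O
F7 | step 9 | chlorodiol acetate: 3α-Cl, 4β-OH, 5β-OH, 6β-OAc | CC(C)(C)[Si](c1ccccc1)(c1ccccc1)OC[C@@H](O[Si](C)(C)C(C)(C)C)[C@H]1C[C@H](Cl)[C@@](C)(O)[C@@H](O)[C@H]1OC(C)=O
F8 | step 14 | β-hydroxysilane: C7 tertiary alcohol bearing CH2SiMe3 and CH2OTBDPS (C7 epimers) | CC(C)(C)[Si](c1ccccc1)(c1ccccc1)OCC(O)(C[Si](C)(C)C)[C@H]1C[C@H](Cl)[C@@](C)(O)[C@@H](OC(=O)/C(C)=C\C)[C@H]1OC(C)=O
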